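## Retrosynthetic overview

1. The target is two 8-acyl-5,7-dihydroxy-2,2-dimethylchromans (ring A with the (R)-2-methylbutanoyl group, ring B with the isobutyryl group) joined C6–CH(5-methylhexyl)–C6'. The strategy rests on one feature: in each chroman O1 is bonded to C8a, the carbon ortho to the C8 ketone. Both O1–C8a bonds are therefore cut back to a C8a–F bond and a tertiary alkoxide on the C4a side chain (ketone-activated intramolecular SNAr, fluorine holding the place of oxygen).
2. Ring order: both benzene rings come ready-made from 5-fluororesorcinol. Both dihydropyran rings are closed together in the last skeletal step, then the four MOM ethers are removed.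
3. The tertiary alcohols come from Markovnikov hydration of two prenyl groups. The 5-methylhexyl chain comes from deoxygenation of a 6-methyl-3-oxoheptyl chain.
4. The methine C–aryl bond and its (R) configuration come from a [Rh(OH)((S)-binap)]2-catalysed 1,4-addition of the ring B boronate to the ring A (E)-enone (ring A aldehyde plus 5-methylhexan-2-one).
5. Both rings branch from one aryl bromide: bis-MOM 5-fluororesorcinol is brominated at C2 and prenylated at one F/OMOM-flanked carbon. The bromine then becomes CHO (ring A) or Bpin (ring B), and the last ring C–H takes the acyl group.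

Key step: step 14

Assumption: n-BuLi in THF should metalate 1-fluoro-3,5-bis(methoxymethoxy)benzene at C2, between the two chelating MOM ethers, in preference to the F/OMOM-flanked C4; a minor C4 isomer would be removed at the first chromatography.

## Route

Step 1
Reactants: 1 5-fluorobenzene-1,3-diol
Product: 2 1-fluoro-3,5-bis(methoxymethoxy)benzene
Conditions: MOMCl, i-Pr2NEt, CH2Cl2, 0 °C → rt
Reagents that add atoms: chloromethyl methyl ether, COCCl
Why: Double O-alkylation of the phenols by MOMCl under amine base (Williamson-type etherification) should give the bis-MOM ether whose oxygens direct the later metalations and stay inert to base.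

Step 2
Reactants: 2 1-fluoro-3,5-bis(methoxymethoxy)benzene
Product: 4 2-bromo-5-fluoro-1,3-bis(methoxymethoxy)benzene, via aryllithium 3 (not isolated)
Conditions: n-BuLi, THF, 0 °C; BrCCl2CCl2Br, −78 °C → rt
Reagents that add atoms: 1,2-dibromo-1,1,2,2-tetrachloroethane, BrC(Cl)(Cl)C(Cl)(Cl)Br
Why: Directed ortho metalation at C2, where both MOM ethers chelate lithium, followed by electrophilic bromination places at C2 a halogen that blocks this site during the later ring metalations and serves as the handle for the formyl group of ring A and the boron of ring B.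

Step 3
Reactants: 4 2-bromo-5-fluoro-1,3-bis(methoxymethoxy)benzene, 5 prenyl bromide (1-bromo-3-methylbut-2-ene)
Product: 7 2-bromo-5-fluoro-1,3-bis(methoxymethoxy)-4-(3-methylbut-2-en-1-yl)benzene, via aryllithium 6 (not isolated)
Conditions: LDA, THF, −78 °C; CuBr·SMe2 (20 mol%), prenyl bromide, −78 → −30 °C
Reagents that add atoms: none
Why: The amide base removes one of the two equivalent acidic C–H flanked by F and OMOM without bromine–lithium exchange (directed ortho metalation), and CuBr·SMe2-catalysed SN2 allylation at the primary carbon of prenyl bromide should install the prenyl group at low temperature, before the ortho-fluoro aryllithium can lose LiF.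

Step 4
Reactants: 7 2-bromo-5-fluoro-1,3-bis(methoxymethoxy)-4-(3-methylbut-2-en-1-yl)benzene
Product: 9 4-fluoro-2,6-bis(methoxymethoxy)-3-(3-methylbut-2-en-1-yl)benzaldehyde, via aryllithium 8 (not isolated)
Conditions: n-BuLi, THF, −78 °C; DMF, −78 °C → rt; AcOH/H2O
Reagents that add atoms: N,N-dimethylformamide, CN(C)C=O
Why: Bromine–lithium exchange at −78 °C is much faster than deprotonation of the remaining ring C–H, and formylation of the resulting aryllithium with DMF should install the carbon that becomes the methine.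

Step 5
Reactants: 9 4-fluoro-2,6-bis(methoxymethoxy)-3-(3-methylbut-2-en-1-yl)benzaldehyde
Product: 10 2-(dimethoxymethyl)-5-fluoro-1,3-bis(methoxymethoxy)-4-(3-methylbut-2-en-1-yl)benzene
Conditions: HC(OMe)3, PPTS (cat.), MeOH, rt
Reagents that add atoms: trimethyl orthoformate, COC(OC)OC
Why: Acid-catalysed acetalisation masks the aldehyde against the organolithium of the next step, and PPTS is too weak an acid to cleave the aryl MOM ethers or to add methanol to the prenyl alkene.

Step 6
Reactants: 11 (R)-2-methylbutanoic acid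
Product: 13 (2R)-N-methoxy-N,2-dimethylbutanamide, via acyl imidazole 12 (not isolated)
Conditions: CDI, CH2Cl2, rt; MeNH(OMe)·HCl, rt
Reagents that add atoms: N,O-dimethylhydroxylamine hydrochloride, CNOC.Cl
Why: Activation as the acyl imidazole and aminolysis (Weinreb amide formation) involve no base strong enough to enolise the alpha stereocentre, so the (R) configuration should be retained.

Step 7
Reactants: 10 2-(dimethoxymethyl)-5-fluoro-1,3-bis(methoxymethoxy)-4-(3-methylbut-2-en-1-yl)benzene, 13 (2R)-N-methoxy-N,2-dimethylbutanamide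
Product: 16 4-fluoro-2,6-bis(methoxymethoxy)-3-(3-methylbut-2-en-1-yl)-5-[(2R)-2-methylbutanoyl]benzaldehyde, via aryllithium 14 (not isolated), via keto acetal 15 (not isolated)
Conditions: n-BuLi, THF, −78 °C; 13, −78 → −40 °C; AcOH; then PPTS (cat.), acetone/H2O, 40 °C
Reagents that add atoms: water, O
Why: Directed ortho metalation at the last ring C–H and Weinreb ketone synthesis (the chelated tetrahedral adduct blocks over-addition and enolisation, so the (R) centre is carried over) are followed by mild acetal hydrolysis that should spare the aryl MOM ethers.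

Step 8
Reactants: 16 4-fluoro-2,6-bis(methoxymethoxy)-3-(3-methylbut-2-en-1-yl)-5-[(2R)-2-methylbutanoyl]benzaldehyde, 17 5-methylhexan-2-one
Product: 19 (1E)-1-[4-fluoro-2,6-bis(methoxymethoxy)-3-(3-methylbut-2-en-1-yl)-5-[(2R)-2-methylbutanoyl]phenyl]-6-methylhept-1-en-3-one, via aldol adduct 18 (not isolated)
Conditions: LDA, 17, THF, −78 °C; 16; AcOH; then MsCl, Et3N, CH2Cl2, 0 °C → rt
Reagents that add atoms: none
Why: The kinetic methyl-side lithium enolate adds to the aldehyde (directed aldol, chosen over hydroxide-mediated condensation because the fluoride para to the formyl group is open to SNAr by hydroxide or alkoxide), and mesylation with E1cB elimination should give the (E)-enone.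

Step 9
Reactants: 7 2-bromo-5-fluoro-1,3-bis(methoxymethoxy)-4-(3-methylbut-2-en-1-yl)benzene, 20 N-methoxy-N,2-dimethylpropanamide
Product: 22 1-[3-bromo-6-fluoro-2,4-bis(methoxymethoxy)-5-(3-methylbut-2-en-1-yl)phenyl]-2-methylpropan-1-one, via aryllithium 21 (not isolated)
Conditions: LDA, THF, −78 °C; 20, −78 → −40 °C; AcOH
Reagents that add atoms: none
Why: LDA metalation at the last ring C–H (directed ortho metalation) and Weinreb ketone synthesis should give the isobutyryl ketone ortho to fluorine, with the bromide untouched.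

Step 10
Reactants: 22 1-[3-bromo-6-fluoro-2,4-bis(methoxymethoxy)-5-(3-methylbut-2-en-1-yl)phenyl]-2-methylpropan-1-one
Product: 23 1-[6-fluoro-2,4-bis(methoxymethoxy)-5-(3-methylbut-2-en-1-yl)-3-(4,4,5,5-tetramethyl-1,3,2-dioxaborolan-2-yl)phenyl]-2-methylpropan-1-one
Conditions: B2pin2, Pd(OAc)2 (5 mol%), SPhos (10 mol%), KOAc, dioxane, 90 °C
Reagents that add atoms: bis(pinacolato)diboron, CC1(C)OB(OC1(C)C)B1OC(C)(C)C(C)(C)O1
Why: Miyaura borylation with a bulky biarylphosphine should allow oxidative addition of zerovalent palladium into the di-ortho-alkoxy aryl bromide, and acetate is mild enough for the ketone, the prenyl group and the aryl fluoride.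

Step 11
Reactants: 19 ring A (E)-enone, 23 ring B pinacol boronate
Product: 24 (1R)-1-[4-fluoro-2,6-bis(methoxymethoxy)-3-(3-methylbut-2-en-1-yl)-5-[(2R)-2-methylbutanoyl]phenyl]-1-[4-fluoro-2,6-bis(methoxymethoxy)-3-(3-methylbut-2-en-1-yl)-5-(2-methylpropanoyl)phenyl]-6-methylheptan-3-one
Conditions: [Rh(OH)((S)-binap)]2 (2.5 mol%), 23 (1.5 equiv), dioxane/H2O (10:1), 60 °C
Reagents that add atoms: none
Why: In this Hayashi–Miyaura 1,4-addition the aryl group passes from boron to rhodium, the enone inserts and water protonates the rhodium enolate under base-free conditions that protect the alpha stereocentre and the aryl fluorides; the ligand sets the new methine, (S)-BINAP being chosen by analogy with simple (E)-enones to deliver ring B to the Si face of C-beta and so give the (R) centre.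

Step 12
Reactants: 24 diaryl ketone from step 11
Product: 26 (1R)-1-[4-fluoro-2,6-bis(methoxymethoxy)-3-(3-methylbut-2-en-1-yl)-5-[(2R)-2-methylbutanoyl]phenyl]-1-[4-fluoro-2,6-bis(methoxymethoxy)-3-(3-methylbut-2-en-1-yl)-5-(2-methylpropanoyl)phenyl]-6-methylheptane, via tosylhydrazone 25 (not isolated)
Conditions: TsNHNH2, EtOH, 50 °C; evaporate; catecholborane, CHCl3, 0 °C; NaOAc·3H2O, reflux
Reagents that add atoms: none
Why: Only the unhindered dialkyl ketone should condense with tosylhydrazide (both aryl ketones are di-ortho-substituted), and hydride addition, acetate-induced loss of sulfinate and loss of N2 from the diazene (Kabalka-type tosylhydrazone reduction) should give the methylene without touching the prenyl groups or the stereocentres.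

Step 13
Reactants: 26 bis-prenyl bis(aryl fluoride)
Product: 27 (1R)-1-[4-fluoro-3-(3-hydroxy-3-methylbutyl)-2,6-bis(methoxymethoxy)-5-[(2R)-2-methylbutanoyl]phenyl]-1-[4-fluoro-3-(3-hydroxy-3-methylbutyl)-2,6-bis(methoxymethoxy)-5-(2-methylpropanoyl)phenyl]-6-methylheptane
Conditions: Co(acac)2 (20 mol%), PhSiH3, O2 (1 atm), THF, rt
Reagents that add atoms: dioxygen, O=O
Why: In this Mukaiyama hydration, hydrogen-atom transfer to each trisubstituted alkene from the hydride formed from Co(acac)2 and PhSiH3 gives the tertiary radical, which is trapped by O2 and reduced to the tertiary alcohol (Markovnikov) under neutral conditions that leave ketones, MOM ethers and aryl fluorides alone.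

Step 14
Reactants: 27 bis(aryl fluoride) diol
Product: 28 (2R)-1-[6-[(1R)-1-[5,7-bis(methoxymethoxy)-2,2-dimethyl-8-(2-methylpropanoyl)chroman-6-yl]-6-methylheptyl]-5,7-bis(methoxymethoxy)-2,2-dimethylchroman-8-yl]-2-methylbutan-1-one
Conditions: NaH (2.4 equiv), THF/DMF (4:1), 0 °C → rt
Reagents that add atoms: none
Why: Sodium hydride turns both tertiary alcohols into alkoxides, each of which adds to its own C8a to give a Meisenheimer adduct whose charge rests on C8 and the C8 ketone oxygen, and loss of fluoride then restores the arene with the O1–C8a bond in place (addition–elimination SNAr). The closest known reaction type is the base-mediated intramolecular etherification of ortho-fluoroaryl ketones, as used for chromans and xanthones. Each dihydropyran ring, on ring A and on ring B, closes in a 6-exo mode onto the C8a=C8 unit, and the two closures are independent of each other. No stereocentre is formed; the methine and the 2-methylbutanoyl centre are only carried through. Regiochemistry needs no control, because each alkoxide can reach only the fluorine-bearing carbon next to it and O5 and O7 are capped as MOM ethers that sit meta to fluorine and so do not cancel the activation. The selectivity that must be secured is ipso attack ahead of deprotonation alpha to the ring A ketone, which the intramolecular six-membered closure, the low temperature, the small excess of hydride and the hindered, twisted tertiary alpha C–H should favour.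

Step 15
Reactants: 28 tetra-MOM bis-chroman
Product: 29 (2R)-1-[6-[(1R)-1-[5,7-dihydroxy-2,2-dimethyl-8-(2-methylpropanoyl)-3,4-dihydro-2H-chromen-6-yl]-6-methylheptyl]-5,7-dihydroxy-2,2-dimethyl-3,4-dihydro-2H-chromen-8-yl]-2-methylbutan-1-one (CNP0287681.1)
Conditions: HCl in MeOH (1.25 M), 40 °C
Reagents that add atoms: none
Why: Acid-catalysed transacetalisation to methanol should remove all four aryl MOM ethers, while the tertiary-alkyl aryl ethers of the chromans and the hindered ketones are stable to mild methanolic acid.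

## Compound list

1 | 5-fluorobenzene-1,3-diol | Oc1cc(O)cc(F)c1 | starting material
2 | 1-fluoro-3,5-bis(methoxymethoxy)benzene | COCOc1cc(F)cc(OCOC)c1 | intermediate
3 | [4-fluoro-2,6-bis(methoxymethoxy)phenyl]lithium (not isolated) | [Li]c1c(OCOC)cc(F)cc1OCOC | intermediate
4 | 2-bromo-5-fluoro-1,3-bis(methoxymethoxy)benzene | COCOc1cc(F)cc(OCOC)c1Br | intermediate
5 | prenyl bromide (1-bromo-3-methylbut-2-ene) | CC(C)=CCBr | starting material
6 | [3-bromo-6-fluoro-2,4-bis(methoxymethoxy)phenyl]lithium (not isolated) | Brc1c(OCOC)cc(F)c([Li])c1OCOC | intermediate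
7 | 2-bromo-5-fluoro-1,3-bis(methoxymethoxy)-4-(3-methylbut-2-en-1-yl)benzene | Brc1c(OCOC)cc(F)c(CC=C(C)C)c1OCOC | intermediate
8 | [4-fluoro-2,6-bis(methoxymethoxy)-3-(3-methylbut-2-en-1-yl)phenyl]lithium (not isolated) | [Li]c1c(OCOC)cc(F)c(CC=C(C)C)c1OCOC | intermediate
9 | 4-fluoro-2,6-bis(methoxymethoxy)-3-(3-methylbut-2-en-1-yl)benzaldehyde | O=Cc1c(OCOC)cc(F)c(CC=C(C)C)c1OCOC | intermediate
10 | 2-(dimethoxymethyl)-5-fluoro-1,3-bis(methoxymethoxy)-4-(3-methylbut-2-en-1-yl)benzene | COC(OC)c1c(OCOC)cc(F)c(CC=C(C)C)c1OCOC | intermediate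
11 | (R)-2-methylbutanoic acid | CC[C@@H](C)C(=O)O | starting material
12 | (2R)-1-(1H-imidazol-1-yl)-2-methylbutan-1-one (not isolated) | CC[C@@H](C)C(=O)n1ccnc1 | intermediate
13 | (2R)-N-methoxy-N,2-dimethylbutanamide | CC[C@@H](C)C(=O)N(C)OC | intermediate
14 | [3-(dimethoxymethyl)-6-fluoro-2,4-bis(methoxymethoxy)-5-(3-methylbut-2-en-1-yl)phenyl]lithium (not isolated) | COC(OC)c1c(OCOC)c([Li])c(F)c(CC=C(C)C)c1OCOC | intermediate
15 | (2R)-1-[3-(dimethoxymethyl)-6-fluoro-2,4-bis(methoxymethoxy)-5-(3-methylbut-2-en-1-yl)phenyl]-2-methylbutan-1-one (not isolated) | CC[C@@H](C)C(=O)c1c(OCOC)c(C(OC)OC)c(OCOC)c(CC=C(C)C)c1F | intermediate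
16 | 4-fluoro-2,6-bis(methoxymethoxy)-3-(3-methylbut-2-en-1-yl)-5-[(2R)-2-methylbutanoyl]benzaldehyde | CC[C@@H](C)C(=O)c1c(OCOC)c(C=O)c(OCOC)c(CC=C(C)C)c1F | intermediate
17 | 5-methylhexan-2-one | CC(=O)CCC(C)C | starting material
18 | (2R)-1-[6-fluoro-3-(1-hydroxy-6-methyl-3-oxoheptyl)-2,4-bis(methoxymethoxy)-5-(3-methylbut-2-en-1-yl)phenyl]-2-methylbutan-1-one, both carbinol epimers (not isolated) | CC[C@@H](C)C(=O)c1c(OCOC)c(C(O)CC(=O)CCC(C)C)c(OCOC)c(CC=C(C)C)c1F | intermediate
19 | (1E)-1-[4-fluoro-2,6-bis(methoxymethoxy)-3-(3-methylbut-2-en-1-yl)-5-[(2R)-2-methylbutanoyl]phenyl]-6-methylhept-1-en-3-one | CC[C@@H](C)C(=O)c1c(OCOC)c(/C=C/C(=O)CCC(C)C)c(OCOC)c(CC=C(C)C)c1F | intermediate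
20 | N-methoxy-N,2-dimethylpropanamide | CC(C)C(=O)N(C)OC | starting material
21 | [3-bromo-6-fluoro-2,4-bis(methoxymethoxy)-5-(3-methylbut-2-en-1-yl)phenyl]lithium (not isolated) | Brc1c(OCOC)c([Li])c(F)c(CC=C(C)C)c1OCOC | intermediate
22 | 1-[3-bromo-6-fluoro-2,4-bis(methoxymethoxy)-5-(3-methylbut-2-en-1-yl)phenyl]-2-methylpropan-1-one | CC(C)C(=O)c1c(OCOC)c(Br)c(OCOC)c(CC=C(C)C)c1F | intermediate
23 | 1-[6-fluoro-2,4-bis(methoxymethoxy)-5-(3-methylbut-2-en-1-yl)-3-(4,4,5,5-tetramethyl-1,3,2-dioxaborolan-2-yl)phenyl]-2-methylpropan-1-one | CC(C)C(=O)c1c(OCOC)c(B2OC(C)(C)C(C)(C)O2)c(OCOC)c(CC=C(C)C)c1F | intermediate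
24 | (1R)-1-[4-fluoro-2,6-bis(methoxymethoxy)-3-(3-methylbut-2-en-1-yl)-5-[(2R)-2-methylbutanoyl]phenyl]-1-[4-fluoro-2,6-bis(methoxymethoxy)-3-(3-methylbut-2-en-1-yl)-5-(2-methylpropanoyl)phenyl]-6-methylheptan-3-one | CC[C@@H](C)C(=O)c1c(OCOC)c([C@H](CC(=O)CCC(C)C)c2c(OCOC)c(CC=C(C)C)c(F)c(C(=O)C(C)C)c2OCOC)c(OCOC)c(CC=C(C)C)c1F | intermediate
25 | 4-methylbenzenesulfonylhydrazone of 24 at the chain ketone (not isolated) | CC[C@@H](C)C(=O)c1c(OCOC)c([C@H](CC(CCC(C)C)=NNS(=O)(=O)c3ccc(C)cc3)c2c(OCOC)c(CC=C(C)C)c(F)c(C(=O)C(C)C)c2OCOC)c(OCOC)c(CC=C(C)C)c1F | intermediate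
26 | (1R)-1-[4-fluoro-2,6-bis(methoxymethoxy)-3-(3-methylbut-2-en-1-yl)-5-[(2R)-2-methylbutanoyl]phenyl]-1-[4-fluoro-2,6-bis(methoxymethoxy)-3-(3-methylbut-2-en-1-yl)-5-(2-methylpropanoyl)phenyl]-6-methylheptane | CC[C@@H](C)C(=O)c1c(OCOC)c([C@H](CCCCC(C)C)c2c(OCOC)c(CC=C(C)C)c(F)c(C(=O)C(C)C)c2OCOC)c(OCOC)c(CC=C(C)C)c1F | intermediate
27 | (1R)-1-[4-fluoro-3-(3-hydroxy-3-methylbutyl)-2,6-bis(methoxymethoxy)-5-[(2R)-2-methylbutanoyl]phenyl]-1-[4-fluoro-3-(3-hydroxy-3-methylbutyl)-2,6-bis(methoxymethoxy)-5-(2-methylpropanoyl)phenyl]-6-methylheptane | CC[C@@H](C)C(=O)c1c(OCOC)c([C@H](CCCCC(C)C)c2c(OCOC)c(CCC(C)(C)O)c(F)c(C(=O)C(C)C)c2OCOC)c(OCOC)c(CCC(C)(C)O)c1F | intermediate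
28 | (2R)-1-[6-[(1R)-1-[5,7-bis(methoxymethoxy)-2,2-dimethyl-8-(2-methylpropanoyl)chroman-6-yl]-6-methylheptyl]-5,7-bis(methoxymethoxy)-2,2-dimethylchroman-8-yl]-2-methylbutan-1-one | CC[C@@H](C)C(=O)c1c(OCOC)c([C@H](CCCCC(C)C)c2c(OCOC)c3c(c(C(=O)C(C)C)c2OCOC)OC(C)(C)CC3)c(OCOC)c2c1OC(C)(C)CC2 | intermediate
29 | (2R)-1-[6-[(1R)-1-[5,7-dihydroxy-2,2-dimethyl-8-(2-methylpropanoyl)-3,4-dihydro-2H-chromen-6-yl]-6-methylheptyl]-5,7-dihydroxy-2,2-dimethyl-3,4-dihydro-2H-chromen-8-yl]-2-methylbutan-1-one | CC[C@@H](C)C(=O)c1c(O)c([C@H](CCCCC(C)C)c2c(O)c3c(c(C(=O)C(C)C)c2O)OC(C)(C)CC3)c(O)c2c1OC(C)(C)CC2 | target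

## Step count and risks

Total step count: 15. Longest linear sequence: 12 steps (steps 1, 2, 3, 4, 5, 7, 8, 11, 12, 13, 14, 15).

Steps most likely to fail:

1. Step 11. Aryl transfer and enone insertion at two doubly ortho-flanked centres may be so slow with [Rh(OH)((S)-binap)]2 that protodeboronation of 23 overtakes addition, or the facial discrimination may be weak. Fallback, setting out from 19 and 23 and returning at 24: the union is run without asymmetric induction using the more active diene complex [Rh(OH)(cod)]2 in dioxane/H2O. This should give 24 together with its methine epimer, (1S)-1-[4-fluoro-2,6-bis(methoxymethoxy)-3-(3-methylbut-2-en-1-yl)-5-[(2R)-2-methylbutanoyl]phenyl]-1-[4-fluoro-2,6-bis(methoxymethoxy)-3-(3-methylbut-2-en-1-yl)-5-(2-methylpropanoyl)phenyl]-6-methylheptan-3-one F1. Because ring A already carries the (R)-2-methylbutanoyl centre the two are diastereomers, to be separated by preparative HPLC on a cellulose-based chiral stationary phase; 24 then re-enters at step 12.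

2. Step 14. Proton abstraction alpha to the ring A ketone by alkoxide or hydride may compete with ipso attack and erode the 2-methylbutanoyl centre, or the second closure may stall. Fallback, setting out from 26 (step 13 is skipped) and returning at 28: the oxygen is placed on C8a first and each ring is closed from the other end. Treatment of 26 with acetohydroxamic acid and K2CO3 in DMSO at 80 °C (SNAr by a hydroxide surrogate at the same ketone-activated fluorides, then Lossen-type fragmentation) should give the bis-phenol (1R)-1-[4-hydroxy-2,6-bis(methoxymethoxy)-3-(3-methylbut-2-en-1-yl)-5-[(2R)-2-methylbutanoyl]phenyl]-1-[4-hydroxy-2,6-bis(methoxymethoxy)-3-(3-methylbut-2-en-1-yl)-5-(2-methylpropanoyl)phenyl]-6-methylheptane F2. In F2 only the C8a hydroxyl is free, since O5 and O7 remain MOM-protected. Acid-free Markovnikov hydroalkoxylation of both prenyl groups by hydrogen-atom transfer (Co(salen) catalyst, N-fluoro-2,4,6-trimethylpyridinium tetrafluoroborate, 1,1,3,3-tetramethyldisiloxane, PhCF3, rt) then closes both dihydropyran rings at O1–C2 and should give 28.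

3. Step 2. Deprotonation at the F/OMOM-flanked C4 may compete with C2 metalation and give a regioisomeric lithio species, which would carry the wrong substitution pattern into both rings. Fallback, setting out from 1 and returning at 3: C2 is marked by halogen before protection, so that regiochemistry rests on electrophilic substitution and not on the metalation. Iodination of 1 with I2 and NaHCO3 in water, which for resorcinols goes between the two hydroxyls, should give 5-fluoro-2-iodobenzene-1,3-diol F3. MOMCl with i-Pr2NEt then gives 5-fluoro-2-iodo-1,3-bis(methoxymethoxy)benzene F4, and iodine–lithium exchange with n-BuLi in THF at −78 °C generates aryllithium 3 without regiochemical ambiguity, to be brominated with BrCCl2CCl2Br as in step 2; the bromide 4 is kept as the working halide because the amide-base metalations of steps 3 and 9 are planned around the less exchange-prone bromine.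

Further compounds

F1 | step 11 | (1S)-1-[4-fluoro-2,6-bis(methoxymethoxy)-3-(3-methylbut-2-en-1-yl)-5-[(2R)-2-methylbutanoyl]phenyl]-1-[4-fluoro-2,6-bis(methoxymethoxy)-3-(3-methylbut-2-en-1-yl)-5-(2-methylpropanoyl)phenyl]-6-methylheptan-3-one | CC[C@@H](C)C(=O)c1c(OCOC)c([C@@H](CC(=O)CCC(C)C)c2c(OCOC)c(CC=C(C)C)c(F)c(C(=O)C(C)C)c2OCOC)c(OCOC)c(CC=C(C)C)c1F
F2 | step 14 | (1R)-1-[4-hydroxy-2,6-bis(methoxymethoxy)-3-(3-methylbut-2-en-1-yl)-5-[(2R)-2-methylbutanoyl]phenyl]-1-[4-hydroxy-2,6-bis(methoxymethoxy)-3-(3-methylbut-2-en-1-yl)-5-(2-methylpropanoyl)phenyl]-6-methylheptane | CC[C@@H](C)C(=O)c1c(OCOC)c([C@H](CCCCC(C)C)c2c(OCOC)c(CC=C(C)C)c(O)c(C(=O)C(C)C)c2OCOC)c(OCOC)c(CC=C(C)C)c1O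
F3 | step 2 | 5-fluoro-2-iodobenzene-1,3-diol | Oc1cc(F)cc(O)c1I
F4 | step 2 | 5-fluoro-2-iodo-1,3-bis(methoxymethoxy)benzene | COCOc1cc(F)cc(OCOC)c1I
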